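## Retrosynthetic overview

- **Feature:** in ring A the four neighbouring carbons C5, C6, C7 and C8 all carry oxygen, and O–C5 and O–C8 are para. This C4O4 strip is a squaric acid unit, so C5–C8 are traced back to a cyclobutenone.
- **End game, 21 ⇐ 20 ⇐ 19 ⇐ 18:** hydrogenolysis of the ring B benzyl ethers, acid cleavage of the C7 tert-butyl ether, and methylation of the free C8 phenol.
- **Key disconnections, 18 ⇐ 15 ⇐ 10 + 13:** cyclobutenone opening and 6π closure onto the pyranone CH form the C8–C8a bond and ring A. Addition of the C5-magnesiated pyranone to the mixed squarate forms the C4a–C5 bond.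
- **Ring C, 10 ⇐ 4 + 7:** acylation of an iodinated methoxymethylene ketone, then acid closure. The iodine is built in before the ring exists, because iodination of a finished 2-arylpyranone would be expected at C3 or on ring B.
- **Ring order:** ring B is bought, ring C is closed in step 5, the four-membered ring comes from dimethyl squarate, and ring A is closed last in step 8.

Key step: step 8

Assumption: the target has no stereocenter. Adduct 15 is carried as the racemate because its only stereocenter is lost in step 8, and the alkene geometry of 7 is lost in the ring closure of step 5.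

## Route

Step 1
Reactants: 1 methyl 3,5-dihydroxy-4-methoxybenzoate
Product: 2 methyl 3,5-bis(benzyloxy)-4-methoxybenzoate
Conditions: BnBr (2.4 equiv), K2CO3 (3 equiv), DMF, 60 °C
Reagents that add atoms: benzyl bromide, BrCc1ccccc1
Why: Williamson ether synthesis alkylates both phenols, and the benzyl ethers should be inert to every later step up to the final hydrogenolysis.

Step 2
Reactants: 2 methyl 3,5-bis(benzyloxy)-4-methoxybenzoate
Product: 3 3,5-bis(benzyloxy)-4-methoxybenzoic acid
Conditions: LiOH (3 equiv), THF–MeOH–H2O, 50 °C; then 1 M HCl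
Reagents that add atoms: lithium hydroxide, [Li+].[OH-]
Why: Ester saponification (acyl substitution by hydroxide) should free the acid without touching the aryl ethers.

Step 3
Reactants: 3 3,5-bis(benzyloxy)-4-methoxybenzoic acid
Product: 4 3,5-bis(benzyloxy)-4-methoxybenzoyl chloride
Conditions: (COCl)2 (1.3 equiv), DMF (cat.), CH2Cl2, 0 °C to rt; evaporate and use crude
Reagents that add atoms: oxalyl chloride, O=C(Cl)C(=O)Cl
Why: Acid chloride formation through the chloroiminium species from oxalyl chloride and DMF runs cold and without strong acid, which benzyl ethers tolerate.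

Step 4
Reactants: 5 (E)-4-methoxybut-3-en-2-one
Product: 7 (Z)-3-iodo-4-methoxybut-3-en-2-one, via chloro iodo adduct 6 (not isolated)
Conditions: ICl (1.05 equiv), CH2Cl2, −78 to 0 °C; then Et3N (1.5 equiv), 0 °C to rt; exclude light
Reagents that add atoms: iodine monochloride, ICl
Why: Halogenation–dehydrohalogenation of a β-alkoxy enone puts iodine on the nucleophilic α-carbon and chloride on the oxocarbenium carbon, and E1cB loss of HCl restores the alkene, which fixes the halogen at the future pyranone C5.

Step 5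
Reactants: 4 3,5-bis(benzyloxy)-4-methoxybenzoyl chloride; 7 (Z)-3-iodo-4-methoxybut-3-en-2-one
Product: 10 2-[3,5-bis(benzyloxy)-4-methoxyphenyl]-5-iodo-4H-pyran-4-one, via lithium dienolate 8 (not isolated), via iodo enol ether diketone 9 (not isolated)
Conditions: 7 (2.1 equiv), LiN(SiMe3)2 (2.1 equiv), THF, −78 °C; 4 (1.0 equiv), −78 °C; sat. NH4Cl; crude 9, CF3CO2H (0.2 equiv), toluene, rt
Reagents that add atoms: none
Why: Kinetic deprotonation of the methyl ketone and Claisen-type C-acylation by the acid chloride (the second equivalent of enolate takes up the acidic diketone proton) should give 9, whose enol oxygen adds to the methoxy-bearing carbon and expels methanol under acid, which is the established γ-pyranone synthesis from methoxymethylene ketones.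

Step 6
Reactants: 11 dimethyl squarate; 12 potassium tert-butoxide
Product: 13 3-tert-butoxy-4-methoxycyclobut-3-ene-1,2-dione
Conditions: KOtBu (1.0 equiv), THF, −78 to −40 °C; sat. NH4Cl
Reagents that add atoms: potassium tert-butoxide (12), CC(C)(C)[O-].[K+]
Why: Addition–elimination at a vinylogous ester carbon of the squarate (transetherification) exchanges one methoxy group, and one equivalent of the bulky alkoxide at low temperature should stop the reaction at the mixed diester.

Step 7
Reactants: 10 2-[3,5-bis(benzyloxy)-4-methoxyphenyl]-5-iodo-4H-pyran-4-one; 13 3-tert-butoxy-4-methoxycyclobut-3-ene-1,2-dione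
Product: 15 racemic 4-{6-[3,5-bis(benzyloxy)-4-methoxyphenyl]-4-oxo-4H-pyran-3-yl}-2-tert-butoxy-4-hydroxy-3-methoxycyclobut-2-en-1-one, via pyranylmagnesium chloride 14 (not isolated)
Conditions: iPrMgCl·LiCl (1.05 equiv), THF, −60 °C, 30 min; transfer into 13 (1.3 equiv), THF, −78 °C; sat. NH4Cl at −78 °C
Reagents that add atoms: none
Why: Iodine–magnesium exchange with the turbo-Grignard reagent is fast on an α-iodo vinylogous ester and should outrun addition to the pyranone, after which the alkenylmagnesium adds 1,2 to the squarate carbonyl that lies next to the methoxy-bearing carbon and away from the bulky tert-butoxy group; the carbinol stereocenter forms as a racemate and is erased in step 8.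

Step 8
Reactants: 15 racemic 4-{6-[3,5-bis(benzyloxy)-4-methoxyphenyl]-4-oxo-4H-pyran-3-yl}-2-tert-butoxy-4-hydroxy-3-methoxycyclobut-2-en-1-one
Product: 18 2-[3,5-bis(benzyloxy)-4-methoxyphenyl]-7-tert-butoxy-5,8-dihydroxy-6-methoxy-4H-chromen-4-one, via dienylketene 16 (not isolated), via cyclohexadienone 17 (not isolated)
Conditions: degassed toluene (0.02 M), 110 °C, argon, base-washed glassware; concentrate and use at once
Reagents that add atoms: none
Why: Heat breaks the C1–C4 bond of the cyclobutenone in a conrotatory 4π opening in which the donor hydroxyl turns outward and the pyranyl group inward, so dienylketene 16 is born with its ketene carbon beside the O–CH= carbon of the pyranone. A disrotatory 6π electrocyclization joins the ketene carbon (future C8) to that carbon (future C8a) and closes the six-membered carbocycle ring A as cyclohexadienone 17, and shift of the C8a hydrogen to oxygen aromatizes it to hydroquinone 18. The closest known reaction type is the Moore ring expansion of 4-alkenyl- and 4-heteroaryl-4-hydroxycyclobutenones (furyl and thienyl adducts among them), of which the 4-oxopyran-3-yl adduct is a new member whose C=C bond has little aromatic stabilization to lose. The step needs closure at the pyranone CH and not at the pyranone carbonyl oxygen: the hydrogen bond from the enol hydroxyl to that carbonyl (the later C5–OH···O=C4 chelate) holds the rotamer that turns the CH toward the ketene, and attack by the oxygen would have to form a seven-membered ring. No stereocenter is set, since the carbinol carbon of 15 and C8a of 17 both end as sp2 carbons, and the order 6-methoxy/7-tert-butoxy is handed on unchanged from 15. Oxygen-free toluene at no more than 110 °C should protect the hydroquinone from oxidation and the tert-butyl ether from thermal loss of isobutene.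

Step 9
Reactants: 18 2-[3,5-bis(benzyloxy)-4-methoxyphenyl]-7-tert-butoxy-5,8-dihydroxy-6-methoxy-4H-chromen-4-one
Product: 19 2-[3,5-bis(benzyloxy)-4-methoxyphenyl]-7-tert-butoxy-5-hydroxy-6,8-dimethoxy-4H-chromen-4-one
Conditions: MeI (1.2 equiv), K2CO3 (1.2 equiv), degassed acetone, rt, argon
Reagents that add atoms: iodomethane, CI
Why: Williamson methylation under mild carbonate conditions should take only the free C8 phenol, because the C5 hydroxyl is held in a hydrogen bond to the C4 carbonyl (the classical partial methylation of 5,8-dihydroxyflavones), and argon keeps the hydroquinone from going to the quinone.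

Step 10
Reactants: 19 2-[3,5-bis(benzyloxy)-4-methoxyphenyl]-7-tert-butoxy-5-hydroxy-6,8-dimethoxy-4H-chromen-4-one
Product: 20 2-[3,5-bis(benzyloxy)-4-methoxyphenyl]-5,7-dihydroxy-6,8-dimethoxy-4H-chromen-4-one
Conditions: CF3CO2H–CH2Cl2 (1:4), 0 °C to rt
Reagents that add atoms: none
Why: Acidolysis of the aryl tert-butyl ether through the tert-butyl cation (E1) should release the C7 phenol, while methyl and benzyl aryl ethers persist at this temperature.

Step 11
Reactants: 20 2-[3,5-bis(benzyloxy)-4-methoxyphenyl]-5,7-dihydroxy-6,8-dimethoxy-4H-chromen-4-one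
Product: 21 2-(3,5-dihydroxy-4-methoxyphenyl)-5,7-dihydroxy-6,8-dimethoxy-4H-chromen-4-one (CNP0185233.0)
Conditions: H2 (1 atm), 10% Pd/C, EtOAc–MeOH, rt
Reagents that add atoms: none
Why: Catalytic hydrogenolysis should cleave the two benzyl aryl ethers at one atmosphere and leave the flavone C2=C3 bond and the methyl ethers intact.

## Compound list

| No. | Name | SMILES | Role |
|---|---|---|---|
| 1 | methyl 3,5-dihydroxy-4-methoxybenzoate | COC(=O)c1cc(O)c(OC)c(O)c1 | starting material |
| 2 | methyl 3,5-bis(benzyloxy)-4-methoxybenzoate | COC(=O)c1cc(OCc2ccccc2)c(OC)c(OCc2ccccc2)c1 | intermediate |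
| 3 | 3,5-bis(benzyloxy)-4-methoxybenzoic acid | OC(=O)c1cc(OCc2ccccc2)c(OC)c(OCc2ccccc2)c1 | intermediate |
| 4 | 3,5-bis(benzyloxy)-4-methoxybenzoyl chloride | ClC(=O)c1cc(OCc2ccccc2)c(OC)c(OCc2ccccc2)c1 | intermediate |
| 5 | (E)-4-methoxybut-3-en-2-one | CO/C=C/C(C)=O | starting material |
| 6 | 4-chloro-3-iodo-4-methoxybutan-2-one (racemic diastereomer mixture, formed in the flask) | COC(Cl)C(I)C(C)=O | intermediate |
| 7 | (Z)-3-iodo-4-methoxybut-3-en-2-one | CO/C=C(\I)C(C)=O | intermediate |
| 8 | lithium (Z)-3-iodo-4-methoxybuta-1,3-dien-2-olate (formed in the flask) | CO/C=C(\I)C(=C)[O-].[Li+] | intermediate |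
| 9 | (Z)-1-[3,5-bis(benzyloxy)-4-methoxyphenyl]-4-iodo-5-methoxypent-4-ene-1,3-dione (crude, not purified) | CO/C=C(\I)C(=O)CC(=O)c1cc(OCc2ccccc2)c(OC)c(OCc2ccccc2)c1 | intermediate |
| 10 | 2-[3,5-bis(benzyloxy)-4-methoxyphenyl]-5-iodo-4H-pyran-4-one | O=c1cc(-c2cc(OCc3ccccc3)c(OC)c(OCc3ccccc3)c2)occ1I | intermediate |
| 11 | dimethyl squarate (3,4-dimethoxycyclobut-3-ene-1,2-dione) | COC1=C(OC)C(=O)C1=O | starting material |
| 12 | potassium tert-butoxide | CC(C)(C)[O-].[K+] | starting material |
| 13 | 3-tert-butoxy-4-methoxycyclobut-3-ene-1,2-dione | COC1=C(OC(C)(C)C)C(=O)C1=O | intermediate |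
| 14 | {6-[3,5-bis(benzyloxy)-4-methoxyphenyl]-4-oxo-4H-pyran-3-yl}magnesium chloride (formed in the flask) | O=c1cc(-c2cc(OCc3ccccc3)c(OC)c(OCc3ccccc3)c2)occ1[Mg]Cl | intermediate |
| 15 | racemic 4-{6-[3,5-bis(benzyloxy)-4-methoxyphenyl]-4-oxo-4H-pyran-3-yl}-2-tert-butoxy-4-hydroxy-3-methoxycyclobut-2-en-1-one | O=C1C(OC(C)(C)C)=C(OC)C1(O)c1coc(-c2cc(OCc3ccccc3)c(OC)c(OCc3ccccc3)c2)cc1=O | intermediate |
| 16 | (Z)-dienylketene, pyranyl group cis to the ketene arm: 2-tert-butoxy-4-hydroxy-3-methoxy-4-(6-aryl-4-oxo-4H-pyran-3-yl)buta-1,3-dien-1-one (formed in the flask) | O=C=C(OC(C)(C)C)/C(OC)=C(/O)c1coc(-c2cc(OCc3ccccc3)c(OC)c(OCc3ccccc3)c2)cc1=O | intermediate |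
| 17 | racemic 2-[3,5-bis(benzyloxy)-4-methoxyphenyl]-7-tert-butoxy-5-hydroxy-6-methoxy-8aH-chromene-4,8-dione (formed in the flask) | O=C1C(OC(C)(C)C)=C(OC)C(O)=C2C(=O)C=C(c3cc(OCc4ccccc4)c(OC)c(OCc4ccccc4)c3)OC12 | intermediate |
| 18 | 2-[3,5-bis(benzyloxy)-4-methoxyphenyl]-7-tert-butoxy-5,8-dihydroxy-6-methoxy-4H-chromen-4-one | COc1c(O)c2c(=O)cc(-c3cc(OCc4ccccc4)c(OC)c(OCc4ccccc4)c3)oc2c(O)c1OC(C)(C)C | intermediate |
| 19 | 2-[3,5-bis(benzyloxy)-4-methoxyphenyl]-7-tert-butoxy-5-hydroxy-6,8-dimethoxy-4H-chromen-4-one | COc1c(O)c2c(=O)cc(-c3cc(OCc4ccccc4)c(OC)c(OCc4ccccc4)c3)oc2c(OC)c1OC(C)(C)C | intermediate |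
| 20 | 2-[3,5-bis(benzyloxy)-4-methoxyphenyl]-5,7-dihydroxy-6,8-dimethoxy-4H-chromen-4-one | COc1c(O)c2c(=O)cc(-c3cc(OCc4ccccc4)c(OC)c(OCc4ccccc4)c3)oc2c(OC)c1O | intermediate |
| 21 | 2-(3,5-dihydroxy-4-methoxyphenyl)-5,7-dihydroxy-6,8-dimethoxy-4H-chromen-4-one (CNP0185233.0) | COc1c(O)cc(-c2cc(=O)c3c(O)c(OC)c(O)c(OC)c3o2)cc1O | target |

## Step count

Total step count: 11. Longest linear sequence: 9 (steps 1, 2, 3, 5, 7, 8, 9, 10, 11).

## Steps most likely to fail

**Step 8.** The carbon that must accept the ketene is the β-carbon of an enone and is therefore electron-poor. Ring closure may be slow enough that ketene dimerization, trapping by adventitious nucleophiles, or thermal loss of isobutene from the tert-butyl vinylogous ester takes over.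

The fallback gives up the squarate and builds ring A from a phloroglucinol core. It sets out from 4.
- Commercial 2,4,6-trihydroxyacetophenone is converted to its polyanion with excess LiN(SiMe3)2 in THF (−78 °C to rt). Acylation of its methyl carbon by 4 gives 1-[3,5-bis(benzyloxy)-4-methoxyphenyl]-3-(2,4,6-trihydroxyphenyl)propane-1,3-dione F1.
- Cyclodehydration (AcOH, catalytic H2SO4, 95 °C) gives 2-[3,5-bis(benzyloxy)-4-methoxyphenyl]-5,7-dihydroxy-4H-chromen-4-one F2.
- N-Bromosuccinimide (2 equiv, CH2Cl2, 0 °C) brominates the far more activated ring A to give the 6,8-dibromo-5,7-dihydroxyflavone F3.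
- Copper-catalysed methoxylation (NaOMe, CuBr, DMF–MeOH, 110 °C), as known for 6,8-dibromo-5,7-dihydroxyflavones, replaces both bromines.

The fallback comes back to the route at 20.

**Step 7.** In 14 the C–Mg bond lies anti to the ring C–O bond, and the leaving group would be a stabilized diketone enolate. The magnesiated pyranone may therefore open to an ynone by β-elimination before it meets the squarate. Attack at both squarate carbonyls would further erode the outcome.

The fallback uses a dihydropyranone, in which the same elimination would have to expel a plain alkoxide. It sets out from 4.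
- LiAlH(OtBu)3 (THF, −78 °C) gives 3,5-bis(benzyloxy)-4-methoxybenzaldehyde F4.
- Hetero-Diels–Alder reaction with (E)-1-methoxy-3-(trimethylsilyloxy)buta-1,3-diene (ZnCl2, THF; then CF3CO2H) gives racemic 2-[3,5-bis(benzyloxy)-4-methoxyphenyl]-2,3-dihydro-4H-pyran-4-one F5.
- I2–pyridine in CH2Cl2 iodinates the only enone α-carbon and gives the 5-iodo-2,3-dihydropyranone F6.
- iPrMgCl·LiCl (THF, −40 °C) gives the dihydropyranylmagnesium chloride F7, and addition to 13 at −78 °C gives the dihydropyranyl hydroxycyclobutenone F8 as a diastereomer mixture.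
- Thermolysis as in step 8 gives the racemic 7-tert-butoxy-5,8-dihydroxy-6-methoxyflavanone F9, and MeI–K2CO3 gives the racemic 7-tert-butoxy-5-hydroxy-6,8-dimethoxyflavanone F10.
- Dehydrogenation with I2 in pyridine at 90 °C is the known conversion of flavanones to flavones.

The fallback comes back to the route at 19.

**Step 5.** O-acylation of the dienolate, loss of HI from the iodo enol ether under the amide base, or loss of iodine by protonation during the acid closure may cut into the pyranone.

The fallback brings the iodine in after the acylation and lets it trigger the ring closure. It sets out from 4.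
- The lithium enolate of commercial (E)-4-(dimethylamino)but-3-en-2-one (the condensation product of acetone and N,N-dimethylformamide dimethyl acetal) is formed with LiN(SiMe3)2 in THF at −78 °C. Acylation by 4 gives (E)-1-[3,5-bis(benzyloxy)-4-methoxyphenyl]-5-(dimethylamino)pent-4-ene-1,3-dione F11.
- I2 (1.1 equiv, CHCl3, rt) attacks the enaminone α-carbon, the most nucleophilic site. The enol oxygen then closes onto the iminium carbon with loss of dimethylamine, in the way 3-iodochromones are made from o-hydroxyaryl enaminones.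

The fallback comes back to the route at 10.

## Further compounds

F1 | step 8 | 1-[3,5-bis(benzyloxy)-4-methoxyphenyl]-3-(2,4,6-trihydroxyphenyl)propane-1,3-dione | O=C(CC(=O)c1cc(OCc2ccccc2)c(OC)c(OCc2ccccc2)c1)c1c(O)cc(O)cc1O
F2 | step 8 | 2-[3,5-bis(benzyloxy)-4-methoxyphenyl]-5,7-dihydroxy-4H-chromen-4-one | O=c1cc(-c2cc(OCc3ccccc3)c(OC)c(OCc3ccccc3)c2)oc2cc(O)cc(O)c12
F3 | step 8 | 2-[3,5-bis(benzyloxy)-4-methoxyphenyl]-6,8-dibromo-5,7-dihydroxy-4H-chromen-4-one | O=c1cc(-c2cc(OCc3ccccc3)c(OC)c(OCc3ccccc3)c2)oc2c(Br)c(O)c(Br)c(O)c12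
F4 | step 7 | 3,5-bis(benzyloxy)-4-methoxybenzaldehyde | O=Cc1cc(OCc2ccccc2)c(OC)c(OCc2ccccc2)c1
F5 | step 7 | racemic 2-[3,5-bis(benzyloxy)-4-methoxyphenyl]-2,3-dihydro-4H-pyran-4-one | O=C1C=COC(c2cc(OCc3ccccc3)c(OC)c(OCc3ccccc3)c2)C1
F6 | step 7 | racemic 2-[3,5-bis(benzyloxy)-4-methoxyphenyl]-5-iodo-2,3-dihydro-4H-pyran-4-one | O=C1CC(c2cc(OCc3ccccc3)c(OC)c(OCc3ccccc3)c2)OC=C1I
F7 | step 7 | racemic {2-[3,5-bis(benzyloxy)-4-methoxyphenyl]-4-oxo-3,4-dihydro-2H-pyran-5-yl}magnesium chloride | O=C1CC(c2cc(OCc3ccccc3)c(OC)c(OCc3ccccc3)c2)OC=C1[Mg]Cl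
F8 | step 7 | 4-{2-[3,5-bis(benzyloxy)-4-methoxyphenyl]-4-oxo-3,4-dihydro-2H-pyran-5-yl}-2-tert-butoxy-4-hydroxy-3-methoxycyclobut-2-en-1-one (racemic diastereomer mixture) | O=C1C(OC(C)(C)C)=C(OC)C1(O)C1=COC(c2cc(OCc3ccccc3)c(OC)c(OCc3ccccc3)c2)CC1=O
F9 | step 7 | racemic 2-[3,5-bis(benzyloxy)-4-methoxyphenyl]-7-tert-butoxy-5,8-dihydroxy-6-methoxychroman-4-one | COc1c(O)c2c(c(O)c1OC(C)(C)C)OC(c1cc(OCc3ccccc3)c(OC)c(OCc3ccccc3)c1)CC2=O
F10 | step 7 | racemic 2-[3,5-bis(benzyloxy)-4-methoxyphenyl]-7-tert-butoxy-5-hydroxy-6,8-dimethoxychroman-4-one | COc1c(O)c2c(c(OC)c1OC(C)(C)C)OC(c1cc(OCc3ccccc3)c(OC)c(OCc3ccccc3)c1)CC2=O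
F11 | step 5 | (E)-1-[3,5-bis(benzyloxy)-4-methoxyphenyl]-5-(dimethylamino)pent-4-ene-1,3-dione | CN(C)/C=C/C(=O)CC(=O)c1cc(OCc2ccccc2)c(OC)c(OCc2ccccc2)c1
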